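## Retrosynthetic overview

- Drimane numbering is used (ring A: C1–C5, C10; ring B: C5–C10; C11 is the CH2O carbon on C9). The target is the isofraxidin ether of 3β-acetoxy-9βH-drim-7-en-11-ol (C11 on the α face, trans to the C10 methyl), so the aryl ether is cut last (Mitsunobu).
- C11 and the C7=C8 olefin go back to an 11-nor-8-en-7-one: axial conjugate hydroxymethylation at C9, enol triflate, reduction. The C7 oxygen and a C1=C2 olefin are temporary and are removed.
- Key disconnection: C2–C3 and C5–C10 (ring A, formal [3+3]) together with C8–C9 (ring B), back to two acyclic pieces, (E)-2,2-dimethyl-5-oxohept-3-enal and tiglic aldehyde. Ring A forms first, ring B second.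
- Enabling feature: C3 and C5 flank the quaternary gem-dimethyl C4, so C3–C4–C5 is a 1,3-dielectrophile (non-enolisable aldehyde carbon C3, enone β-carbon C5). C2 and C10 are the γ- and α-carbons of a C9 carbonyl (C9–C10(CH3)–C1–C2 is tiglic aldehyde), a 1,3-dinucleophile through its dienamine. The C7 ketone activates C5 and then closes ring B.

Key step: step 3

Assumption: the facial sense of induction of the cinchona primary amine is not predicted here; the pseudo-enantiomer (quinine- or quinidine-derived) that gives the 5α,10β series is used.

## Route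

Step 1
Reactants: 1 3-hydroxy-2,2-dimethylpropanal (from its commercial dimer); 2 diethyl (2-oxobutyl)phosphonate
Product: 3 (E)-7-hydroxy-6,6-dimethylhept-4-en-3-one
Conditions: LiCl, iPr2NEt, MeCN, rt
Reagents that add atoms: none
Why: Horner–Wadsworth–Emmons olefination of the α-quaternary aldehyde with the lithium-chelated β-ketophosphonate anion under a mild amine base should give the (E)-enone (no stereocenter) without retro-aldol cleavage of the hydroxy aldehyde or protection of the primary hydroxyl.

Step 2
Reactants: 3 (E)-7-hydroxy-6,6-dimethylhept-4-en-3-one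
Product: 4 (E)-2,2-dimethyl-5-oxohept-3-enal
Conditions: TEMPO (10 mol %), PhI(OAc)2, CH2Cl2, rt
Reagents that add atoms: none
Why: Oxoammonium (TEMPO) oxidation with PhI(OAc)2 as terminal oxidant should take the neopentyl primary alcohol to the non-enolisable aldehyde without over-oxidation and without touching the enone; no stereocenter is formed.

Step 3
Reactants: 4 (E)-2,2-dimethyl-5-oxohept-3-enal; 5 tiglic aldehyde ((E)-2-methylbut-2-enal, twofold excess)
Product: 8 3β-hydroxy-11-nordrima-1,8-dien-7-one, via vinylogous aldol adduct 6 (not isolated), via ring A keto-aldehyde 7 (not isolated)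
Conditions: 9-amino-9-deoxy-epi-quinine or 9-amino-9-deoxy-epi-quinidine (20 mol %, whichever delivers 8), 2-fluorobenzoic acid (40 mol %), toluene, 25 °C, then 50 °C
Reagents that add atoms: none
Why: Proposed new method: the primary amine turns 5 into a dienamine whose unhindered γ-carbon (C2) adds reversibly to the non-enolisable aldehyde carbon C3 of 4 (vinylogous aldol); the γ-substituted dienamine then adds through its α-carbon C10 to the tethered enone β-carbon C5 (irreversible, because the α-quaternary β,γ-unsaturated aldehyde 7 cannot re-conjugate), and the same amine finally condenses the ethyl ketone with the C9 aldehyde to the ring B enone. The closest known reaction types are amine-catalysed formal [3+3] annulations in which an enal-derived dienamine acts as an α,γ-dinucleophile, the γ-selective dienamine functionalisation of α-branched enals, the intramolecular dienamine α-Michael (Rauhut–Currier-type) cyclisation and the amine-catalysed Robinson annulation of α-branched aldehydes; new is their combination in the order γ-aldol then α-Michael on a 1,3-dielectrophile interrupted by a quaternary carbon. Ring A closes by a 6-(enolexo)-exo-trig Michael addition, helped by the Thorpe–Ingold effect of the C4 gem-dimethyl group, and ring B by a 6-(enolendo)-exo-trig aldol condensation. C10 is set by the catalyst, which shields one face of the C9=C10 enamine and keeps the bulky C9 iminium carbon pseudo-equatorial (methyl axial); C5 and C3 follow from a half-chair transition state with the enone arm and the hydroxyl pseudo-equatorial, and because the aldol step is reversible the C3 epimer that fits this transition state should be funnelled into product (dynamic kinetic resolution). The step needs γ-aldol/α-Michael and not γ-Michael/α-aldol regiochemistry, and ring closure faster than vinylogous dehydration: the α-methyl group blocks intermolecular α-attack, the neopentyl-type C5 blocks intermolecular Michael addition, and the aldehyde of 4 can neither enolise nor form an enamine.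

Step 4
Reactants: 8 3β-hydroxy-11-nordrima-1,8-dien-7-one
Product: 9 3β-acetoxy-11-nordrima-1,8-dien-7-one
Conditions: Ac2O, pyridine, DMAP (10 mol %), CH2Cl2, rt
Reagents that add atoms: acetic anhydride, CC(=O)OC(C)=O
Why: DMAP-catalysed acylation of the hindered allylic secondary alcohol installs the acetate of the target, which also prevents rhodium-mediated redox isomerisation of the allylic alcohol in the next step; C3 is not touched.

Step 5
Reactants: 9 3β-acetoxy-11-nordrima-1,8-dien-7-one
Product: 10 3β-acetoxy-11-nordrim-8-en-7-one
Conditions: H2 (1 atm), RhCl(PPh3)3 (5 mol %), benzene/EtOH, rt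
Reagents that add atoms: none
Why: Homogeneous hydrogenation with RhCl(PPh3)3 should reduce the cis-disubstituted, unconjugated C1=C2 bond in preference to the trisubstituted conjugated enone, and it creates no stereocenter (C1 and C2 become CH2).

Step 6
Reactants: 10 3β-acetoxy-11-nordrim-8-en-7-one
Product: 11 3β-acetoxy-11-[isopropoxy(dimethyl)silyl]-9βH-drim-7-en-7-yl trifluoromethanesulfonate
Conditions: (iPrO)Me2SiCH2MgCl (made in the flask from ClCH2SiMe2(OiPr) and Mg, THF), CuBr·SMe2 (20 mol %), THF, −78 to −30 °C; then N-(5-chloropyridin-2-yl)bis(trifluoromethanesulfonyl)imide, −78 °C to rt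
Reagents that add atoms: (isopropoxydimethylsilyl)methylmagnesium chloride, CC(C)O[Si](C)(C)C[Mg]Cl; N-(5-chloropyridin-2-yl)bis(trifluoromethanesulfonyl)imide, FC(F)(F)S(=O)(=O)N(c1ccc(Cl)cn1)S(=O)(=O)C(F)(F)F
Why: Copper-catalysed conjugate addition of the hydroxymethyl-anion-equivalent Grignard reagent should occur by axial attack on the α face of C9, anti to the axial C10 methyl, which sets the 9α (C11) configuration, and the regiodefined C7 enolate is trapped on oxygen as the enol triflate.

Step 7
Reactants: 11 3β-acetoxy-11-[isopropoxy(dimethyl)silyl]-9βH-drim-7-en-7-yl trifluoromethanesulfonate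
Product: 12 3β-acetoxy-11-[isopropoxy(dimethyl)silyl]-9βH-drim-7-ene
Conditions: Pd(OAc)2 (5 mol %), PPh3 (10 mol %), HCO2H, Bu3N, DMF, 60 °C
Reagents that add atoms: none
Why: Palladium-catalysed formate reduction of the enol triflate (oxidative addition, formate exchange, decarboxylation, reductive elimination) replaces the triflate by hydrogen with the double bond held at C7=C8, which removes the C7 oxygen; no stereocenter changes.

Step 8
Reactants: 12 3β-acetoxy-11-[isopropoxy(dimethyl)silyl]-9βH-drim-7-ene
Product: 13 3β-acetoxy-9βH-drim-7-en-11-ol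
Conditions: 30% H2O2, KF, KHCO3, THF/MeOH, rt
Reagents that add atoms: hydrogen peroxide, OO
Why: Tamao oxidation (fluoride-assisted attack of peroxide on silicon and 1,2-shift of the CH2 group from silicon to oxygen) unmasks the primary C11 alcohol under buffered conditions that the hindered acetate and the trisubstituted alkene should tolerate; C9 is not affected.

Step 9
Reactants: 13 3β-acetoxy-9βH-drim-7-en-11-ol; 14 isofraxidin (7-hydroxy-6,8-dimethoxycoumarin)
Product: 15 7-[(3β-acetoxy-9βH-drim-7-en-11-yl)oxy]-6,8-dimethoxy-2H-chromen-2-one
Conditions: PPh3, DIAD, THF, 0 °C to rt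
Reagents that add atoms: none
Why: In this Mitsunobu etherification the acidic phenol 14 displaces the oxyphosphonium derivative of the primary C11 alcohol in an SN2 step, so no stereocenter is touched and the lactone and the acetate remain intact.

## Compound list

1 | 3-hydroxy-2,2-dimethylpropanal | OCC(C)(C)C=O | starting material
2 | diethyl (2-oxobutyl)phosphonate | CCC(=O)CP(=O)(OCC)OCC | starting material
3 | (E)-7-hydroxy-6,6-dimethylhept-4-en-3-one | CCC(=O)/C=C/C(C)(C)CO | intermediate
4 | (E)-2,2-dimethyl-5-oxohept-3-enal | CCC(=O)/C=C/C(C)(C)C=O | intermediate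
5 | tiglic aldehyde, (E)-2-methylbut-2-enal | C/C=C(\C)C=O | starting material
6 | (2E,5S,7E)-5-hydroxy-2,6,6-trimethyl-9-oxoundeca-2,7-dienal (vinylogous aldol adduct) | CCC(=O)/C=C/C(C)(C)[C@@H](O)C/C=C(\C)C=O | intermediate
7 | 4-hydroxy-1,5,5-trimethyl-6-(2-oxobutyl)cyclohex-2-ene-1-carbaldehyde; hydroxyl, 2-oxobutyl and the C1 methyl on one face, formyl on the other | CCC(=O)C[C@H]1C(C)(C)[C@@H](O)C=C[C@]1(C)C=O | intermediate
8 | 3β-hydroxy-11-nordrima-1,8-dien-7-one (trans ring fusion: 5α-H, 10β-methyl) | C1=C(C)C(=O)C[C@H]2C(C)(C)[C@@H](O)C=C[C@]12C | intermediate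
9 | 3β-acetoxy-11-nordrima-1,8-dien-7-one | C1=C(C)C(=O)C[C@H]2C(C)(C)[C@@H](OC(C)=O)C=C[C@]12C | intermediate
10 | 3β-acetoxy-11-nordrim-8-en-7-one | C1=C(C)C(=O)C[C@H]2C(C)(C)[C@@H](OC(C)=O)CC[C@]12C | intermediate
11 | 3β-acetoxy-11-[isopropoxy(dimethyl)silyl]-9βH-drim-7-en-7-yl trifluoromethanesulfonate (C11 on the α face) | CC(C)O[Si](C)(C)C[C@@H]1C(C)=C(OS(=O)(=O)C(F)(F)F)C[C@H]2C(C)(C)[C@@H](OC(C)=O)CC[C@]12C | intermediate
12 | 3β-acetoxy-11-[isopropoxy(dimethyl)silyl]-9βH-drim-7-ene | CC(C)O[Si](C)(C)C[C@@H]1C(C)=CC[C@H]2C(C)(C)[C@@H](OC(C)=O)CC[C@]12C | intermediate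
13 | 3β-acetoxy-9βH-drim-7-en-11-ol | OC[C@@H]1C(C)=CC[C@H]2C(C)(C)[C@@H](OC(C)=O)CC[C@]12C | intermediate
14 | isofraxidin, 7-hydroxy-6,8-dimethoxy-2H-chromen-2-one | COc1cc2ccc(=O)oc2c(OC)c1O | starting material
15 | 7-[(3β-acetoxy-9βH-drim-7-en-11-yl)oxy]-6,8-dimethoxy-2H-chromen-2-one | COc1cc2ccc(=O)oc2c(OC)c1OC[C@@H]1C(C)=CC[C@H]2C(C)(C)[C@@H](OC(C)=O)CC[C@]12C | target

## Step count and risks

Total steps: 9. Longest linear sequence: 9 steps (1 to 15).

Step 3 (proposed new method). What may go wrong: vinylogous dehydration of the aldol adduct to a dienal before ring A closes, attack of the dienamine γ-carbon on the enone instead of the aldehyde (wrong annulation regiochemistry), or weak facial control in the α-Michael closure. The fallback uses known reactions, sets out from 4 and 5 and returns at 10, so steps 4 and 5 are no longer needed. Compound 5 is converted (TBSOTf, Et3N) into its silyl dienol ether F1. A vinylogous Mukaiyama aldol addition of F1 to the aldehyde of 4 (amino-acid-derived oxazaborolidinone Lewis acid, or BF3·OEt2, CH2Cl2, −78 °C) gives 6 as an isolated compound, with C3 set by the Lewis acid. An amine-salt-catalysed reductive Michael cyclisation with Hantzsch ester (iminium reduction delivers hydrogen to C1 and the resulting enamine adds to the enone) gives the saturated ring A keto-aldehyde F2, with C5 and C10 controlled by the equatorial C3 hydroxyl. KOH in MeOH closes ring B to the hydroxy enone F3, and acetylation (Ac2O, pyridine, DMAP) gives 10.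

Step 6. What may go wrong: enolisation of the ketone at C6 by the Grignard reagent instead of addition to the hindered β-carbon C9, or incomplete O-triflation of the hindered magnesium enolate. The fallback sets out from 10 and returns at 12. Luche reduction (NaBH4, CeCl3·7H2O, MeOH) should give the equatorial 7β-allylic alcohol F4, and esterification with picolinic acid gives the picolinate F5. Copper-mediated anti-SN2' substitution with the same Grignard reagent (CuBr·SMe2, THF) delivers the silylmethyl group to the α face of C9 and moves the double bond to C7=C8, giving 12 directly.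

Step 9. What may go wrong: slow substitution at the β-branched primary carbinol by the doubly ortho-substituted phenol, with competing elimination towards C9. The fallback sets out from 13 and returns at 15. The alcohol is converted (I2, PPh3, imidazole) into the primary iodide F6, which alkylates the caesium phenoxide of 14 (Cs2CO3, DMF, 50 °C; Williamson ether synthesis).

Further compounds
F1 | step 3 | (1E)-1-(tert-butyldimethylsilyloxy)-2-methylbuta-1,3-diene | C=C/C(C)=C/O[Si](C)(C)C(C)(C)C
F2 | step 3 | 4-hydroxy-1,3,3-trimethyl-2-(2-oxobutyl)cyclohexane-1-carbaldehyde; hydroxyl, 2-oxobutyl and the C1 methyl on one face | CCC(=O)C[C@H]1C(C)(C)[C@@H](O)CC[C@]1(C)C=O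
F3 | step 3 | 3β-hydroxy-11-nordrim-8-en-7-one | C1=C(C)C(=O)C[C@H]2C(C)(C)[C@@H](O)CC[C@]12C
F4 | step 6 | 3β-acetoxy-11-nordrim-8-en-7β-ol | C1=C(C)[C@@H](O)C[C@H]2C(C)(C)[C@@H](OC(C)=O)CC[C@]12C
F5 | step 6 | 3β-acetoxy-11-nordrim-8-en-7β-yl pyridine-2-carboxylate | C1=C(C)[C@@H](OC(=O)c3ccccn3)C[C@H]2C(C)(C)[C@@H](OC(C)=O)CC[C@]12C
F6 | step 9 | 3β-acetoxy-11-iodo-9βH-drim-7-ene | IC[C@@H]1C(C)=CC[C@H]2C(C)(C)[C@@H](OC(C)=O)CC[C@]12C
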